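## Retrosynthetic overview

- Numbering used throughout (also for open-chain intermediates): C1 = CH–O‑senecioate, C2=C3 (E), C4 = quaternary carbon, C5, C6=C7 (C7 bears CH2OH), C8, C9, C10–C11 = oxirane carbons (C11 bears CH3).
- Enabling feature: acyloxy carbon C1 is allylic to C2=C3 and bonded directly to oxirane carbon C11. The C1(O‑acyl)–C11(O)–C10 triad is therefore the retron of a γ‑acyloxyallyl metal (C1–C3) adding to an α‑chloro methyl ketone (C11=O, C10–Cl). The 11‑membered ring closes first at C1–C11, then the C11 alkoxide displaces C10–Cl to close the oxirane.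
- The seco precursor 29 comes from keto enal 27 and senecioyl chloride; 27 comes from Wittig union at C6=C7 of aldehyde 22 (C1–C6) with ylide 8 (C7–C11).
- C4 is set by Johnson–Claisen chirality transfer from a glyceraldehyde‑derived (S,Z)‑allylic alcohol; C10–Cl is set by organocatalytic α‑chlorination of 4‑chlorobutanal.
- Endgame: cross‑metathesis of the allyl group installs the 4‑hydroxy‑4‑methylpent‑2‑enyl chain, then desilylation.

Key step: step 17

Remark on the chemistry: the sense of induction of 2,5‑diphenylpyrrolidine in step 1 is assumed from a steric enamine‑shielding model ((2S,5S) catalyst gives the (R)‑2‑chloroaldehyde); if the opposite holds, the antipodal catalyst is used.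

## Route

Step 1
Reactants: 1 4-chlorobutanal
Product: 3 (2S,3R)-3,5-dichloropentan-2-ol, via (R)-2,4-dichlorobutanal 2 (not isolated)
Conditions: NCS, (2S,5S)-2,5-diphenylpyrrolidine (10 mol%), CH2Cl2, 0 °C; pentane, filter; then MeMgBr, Et2O, −78 °C
Reagents that add atoms: N-chlorosuccinimide O=C1CCC(=O)N1Cl; methylmagnesium bromide C[Mg]Br
Why: Enamine-catalysed asymmetric α-chlorination should set the C10–Cl center under catalyst control, and the labile chloroaldehyde is trapped at once by Cornforth-controlled Grignard addition (anti chlorohydrin); the carbinol configuration is inconsequential because C11 is oxidized in step 15.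

Step 2
Reactants: 3 (2S,3R)-3,5-dichloropentan-2-ol
Product: 4 triethyl[(2S,3R)-3,5-dichloropentan-2-yloxy]silane
Conditions: Et3SiCl, imidazole, CH2Cl2, 0 °C
Reagents that add atoms: chlorotriethylsilane CC[Si](Cl)(CC)CC
Why: Routine silylation, which also stops the chloro alcohol from closing to an oxirane or a tetrahydrofuran in the next steps.

Step 3
Reactants: 4 triethyl[(2S,3R)-3,5-dichloropentan-2-yloxy]silane
Product: 5 triethyl[(2S,3R)-3-chloro-5-iodopentan-2-yloxy]silane
Conditions: NaI, acetone, reflux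
Reagents that add atoms: sodium iodide [Na+].[I-]
Why: Finkelstein exchange should occur only at the primary chloride, the secondary chloride beside the silyloxy branch being far slower in SN2.

Step 4
Reactants: 5 triethyl[(2S,3R)-3-chloro-5-iodopentan-2-yloxy]silane; 6 ethyl (triphenylphosphoranylidene)acetate
Product: 8 ethyl (5R,6S)-5-chloro-6-(triethylsilyloxy)-2-(triphenylphosphoranylidene)heptanoate, via C-alkylated phosphonium iodide 7 (not isolated)
Conditions: 6 (2.1 equiv), MeCN, 80 °C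
Reagents that add atoms: none
Why: C-alkylation of a stabilized ylide by a primary iodide followed by transylidation (the second equivalent of 6 acts as base) is the standard entry to α-substituted stabilized ylides.

Step 5
Reactants: 9 (R)-2,2-dimethyl-1,3-dioxolane-4-carbaldehyde; 10 ethyltriphenylphosphonium iodide
Product: 14 (S,Z)-4-(2-iodoprop-1-en-1-yl)-2,2-dimethyl-1,3-dioxolane, via ethylidenetriphenylphosphorane 11 (not isolated), via (1-iodoethyl)triphenylphosphonium iodide 12 (not isolated), via (1-iodoethylidene)triphenylphosphorane 13 (not isolated)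
Conditions: n-BuLi, THF, 0 °C; I2, −78 °C; NaN(SiMe3)2, −20 °C; then 9, −78 → −20 °C
Reagents that add atoms: iodine II
Why: Stork–Zhao-type α-iodo Wittig olefination should give the (Z)-2-iodoalkene (iodine cis to the dioxolane) at low temperature without touching the existing stereocenter.

Step 6
Reactants: 14 (S,Z)-4-(2-iodoprop-1-en-1-yl)-2,2-dimethyl-1,3-dioxolane; 15 allyltributylstannane
Product: 16 (S,Z)-2,2-dimethyl-4-(2-methylpenta-1,4-dien-1-yl)-1,3-dioxolane
Conditions: Pd2(dba)3 (2.5 mol%), AsPh3 (10 mol%), CuI (10 mol%), DMF, 40 °C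
Reagents that add atoms: none
Why: Stille coupling of an alkenyl iodide proceeds with retention, so the allyl group ends up cis to the dioxolane as the Claisen step requires.

Step 7
Reactants: 16 (S,Z)-2,2-dimethyl-4-(2-methylpenta-1,4-dien-1-yl)-1,3-dioxolane
Product: 17 (2S,3Z)-4-methylhepta-3,6-diene-1,2-diol
Conditions: AcOH/H2O (4:1), 40 °C
Reagents that add atoms: none
Why: Mild acetal hydrolysis should free the diol without allylic transposition.

Step 8
Reactants: 17 (2S,3Z)-4-methylhepta-3,6-diene-1,2-diol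
Product: 18 (2S,3Z)-1-(tert-butyldimethylsilyloxy)-4-methylhepta-3,6-dien-2-ol
Conditions: t-BuMe2SiCl (1.05 equiv), imidazole, CH2Cl2, −20 °C
Reagents that add atoms: tert-butyldimethylsilyl chloride CC(C)(C)[Si](C)(C)Cl
Why: Silylation should be selective for the primary over the secondary allylic hydroxyl on steric grounds.

Step 9
Reactants: 18 (2S,3Z)-1-(tert-butyldimethylsilyloxy)-4-methylhepta-3,6-dien-2-ol; 19 triethyl orthoacetate
Product: 21 ethyl (3S,4E)-3-allyl-6-(tert-butyldimethylsilyloxy)-3-methylhex-4-enoate, via mixed ketene acetal 20 (not isolated)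
Conditions: EtCO2H (10 mol%), neat 19, 140 °C, EtOH distilled off
Reagents that add atoms: none
Why: Johnson–Claisen [3,3] rearrangement through a chair with CH2OSi equatorial (the alternative chair suffers A(1,3) strain with the cis allyl group) should transfer the C2 (S) carbinol chirality suprafacially to the quaternary C4 (S) and give the E C2=C3 alkene.

Step 10
Reactants: 21 ethyl (3S,4E)-3-allyl-6-(tert-butyldimethylsilyloxy)-3-methylhex-4-enoate
Product: 22 (3S,4E)-3-allyl-6-(tert-butyldimethylsilyloxy)-3-methylhex-4-enal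
Conditions: i-Bu2AlH (1.1 equiv), CH2Cl2, −78 °C; aq. sodium potassium tartrate
Reagents that add atoms: none
Why: Partial reduction of an ester to the aldehyde via the aluminium hemiacetal that is stable at −78 °C.

Step 11
Reactants: 22 (3S,4E)-3-allyl-6-(tert-butyldimethylsilyloxy)-3-methylhex-4-enal; 8 ethyl (5R,6S)-5-chloro-6-(triethylsilyloxy)-2-(triphenylphosphoranylidene)heptanoate
Product: 23 ethyl (2E,5S,6E)-5-allyl-8-(tert-butyldimethylsilyloxy)-2-[(3R,4S)-3-chloro-4-(triethylsilyloxy)pentyl]-5-methylocta-2,6-dienoate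
Conditions: toluene, 90 °C
Reagents that add atoms: none
Why: Wittig olefination with an α-substituted stabilized ylide should give the E-trisubstituted enoate, which places C5 trans to the carboxyl carbon (the later CH2OH) and cis to C8 as in the target.

Step 12
Reactants: 23 ethyl (2E,5S,6E)-5-allyl-8-(tert-butyldimethylsilyloxy)-2-[(3R,4S)-3-chloro-4-(triethylsilyloxy)pentyl]-5-methylocta-2,6-dienoate
Product: 24 (2E,5S,6E)-5-allyl-8-(tert-butyldimethylsilyloxy)-2-[(3R,4S)-3-chloro-4-(triethylsilyloxy)pentyl]-5-methylocta-2,6-dien-1-ol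
Conditions: i-Bu2AlH (2.5 equiv), CH2Cl2, −78 °C
Reagents that add atoms: none
Why: 1,2-Reduction of the enoate to the allylic alcohol; the secondary chloride and the silyl ethers are inert to the hydride at −78 °C.

Step 13
Reactants: 24 (2E,5S,6E)-5-allyl-8-(tert-butyldimethylsilyloxy)-2-[(3R,4S)-3-chloro-4-(triethylsilyloxy)pentyl]-5-methylocta-2,6-dien-1-ol
Product: 25 tert-butyldiphenylsilyl ether of 24 at the C7 hydroxymethyl group
Conditions: t-BuPh2SiCl, imidazole, DMF, 0 °C
Reagents that add atoms: tert-butyldiphenylsilyl chloride CC(C)(C)[Si](Cl)(c1ccccc1)c1ccccc1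
Why: Routine silylation that gives the C7 CH2OH a group able to outlast removal of the two more labile silyl ethers.

Step 14
Reactants: 25 tert-butyldiphenylsilyl ether of 24
Product: 26 (2E,4S,6E,10R,11S)-4-allyl-7-[(tert-butyldiphenylsilyloxy)methyl]-10-chloro-4-methyldodeca-2,6-diene-1,11-diol
Conditions: HF·pyridine, pyridine, THF, 0 °C → rt
Reagents that add atoms: none
Why: Buffered fluoride should cleave the triethylsilyl and primary tert-butyldimethylsilyl ethers well before the primary tert-butyldiphenylsilyl ether.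

Step 15
Reactants: 26 (2E,4S,6E,10R,11S)-4-allyl-7-[(tert-butyldiphenylsilyloxy)methyl]-10-chloro-4-methyldodeca-2,6-diene-1,11-diol
Product: 27 (2E,4S,6E,10R)-4-allyl-7-[(tert-butyldiphenylsilyloxy)methyl]-10-chloro-4-methyl-11-oxododeca-2,6-dienal
Conditions: Dess–Martin periodinane (3 equiv), NaHCO3, CH2Cl2, 0 °C
Reagents that add atoms: none
Why: Buffered periodinane oxidation converts the allylic alcohol into the enal and the chlorohydrin into the α-chloro ketone under near-neutral conditions that should not epimerize C10.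

Step 16
Reactants: 27 (2E,4S,6E,10R)-4-allyl-7-[(tert-butyldiphenylsilyloxy)methyl]-10-chloro-4-methyl-11-oxododeca-2,6-dienal; 28 3-methylbut-2-enoyl chloride
Product: 29 (2E,4S,6E,10R)-4-allyl-7-[(tert-butyldiphenylsilyloxy)methyl]-1,10-dichloro-4-methyl-11-oxododeca-2,6-dien-1-yl 3-methylbut-2-enoate (C1 epimers)
Conditions: ZnCl2 (5 mol%), CH2Cl2, −20 → 0 °C; used crude
Reagents that add atoms: none
Why: Lewis-acid-catalysed addition of an acyl chloride across an aldehyde C=O gives the 1-chloroalkyl ester and is selective for the aldehyde over the ketone; the C1 epimers and any 3-chloro enol ester allylic isomer converge in step 17.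

Step 17
Reactants: 29 1-chloroallyl senecioate (C1 epimers)
Product: 32 (1R,2E,4S,6E,10S,11R)-4-allyl-7-[(tert-butyldiphenylsilyloxy)methyl]-10,11-epoxy-4,11-dimethylcycloundeca-2,6-dien-1-yl 3-methylbut-2-enoate, via γ-acyloxyallylchromium dichloride 30 (not isolated), via macrocyclic chlorohydrin 31 (not isolated)
Conditions: CrCl2 (8 equiv), THF, 2 mM (syringe pump, 12 h), 25 °C; then 1 M aq. NaOH, 0 °C
Reagents that add atoms: none
Why: Proposed new method: divalent chromium should reduce only the activated C1–Cl bond (α-chloro ketones are inert to CrCl2 in iodide-free THF) to the (E)-γ-acyloxyallylchromium species 30 (trivalent chromium), whose 1,3-metallotropy erases the C1 configuration and allylic isomerism of 29, and 30 adds through C1 to the C11 ketone by a Nozaki–Hiyama-type allylation through a six-membered Cr–O=C11···C1=C2–C3 transition state, after which hydroxide frees chlorohydrin 31 and its C11 alkoxide displaces C10–Cl; the closest known reactions are chromium-mediated α-hydroxyallylation of carbonyl compounds with 3-halopropenyl esters, Nozaki–Hiyama allylation macrocyclizations onto aldehydes, and allylation of α-chloro ketones followed by base closure to epoxides, but their union in a ketone macrocyclization is untested. The 11-membered ring closes by intramolecular SE2′ carbonyl addition (C1–C11) and the oxirane by 3-exo-tet SN2 with inversion at C10. C11 is controlled by the C10 chloride (Cornforth or polar Felkin–Anh attack anti to Cl on the face flanked by H), which gives the anti chlorohydrin with O and Cl antiperiplanar and hence the trans-oxirane (10S,11R). C1 is controlled relative to C11 by the cyclic transition state: the (E)-enol ester places the acyloxy group equatorial and ring closure should place the C10 branch axial and CH3 equatorial, which leads to the 1,11-syn (1R) isomer, while the quaternary C4 stays equatorial and gives the E C2=C3 alkene; C4 carries two exocyclic groups of similar size and should bias little. The step needs regioselectivity for C1 over the neopentyl C3 terminus (which would form a congested 9-membered ring), chemoselectivity of chromium for the allylic chloride over the α-chloro ketone, and cyclization over oligomerization, secured by sterics at C3, by iodide-free THF and by high dilution.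

Step 18
Reactants: 32 macrocyclic epoxy senecioate; 33 2-methylbut-3-en-2-ol
Product: 34 (1R,2E,4S,6E,10S,11R)-7-[(tert-butyldiphenylsilyloxy)methyl]-10,11-epoxy-4-[(2E)-4-hydroxy-4-methylpent-2-en-1-yl]-4,11-dimethylcycloundeca-2,6-dien-1-yl 3-methylbut-2-enoate
Conditions: second-generation Hoveyda–Grubbs catalyst (10 mol%), 33 (10 equiv), CH2Cl2, 40 °C
Reagents that add atoms: none
Why: Cross-metathesis of the terminal allyl group with the tertiary allylic alcohol should be E-selective, and the ring alkenes (C2=C3 flanked by C1 and quaternary C4, trisubstituted C6=C7) and the senecioate alkene are too hindered or electron-poor to compete.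

Step 19
Reactants: 34 silyl-protected target
Product: 35 target
Conditions: Bu4NF, AcOH (1:1), THF, 0 °C → rt
Reagents that add atoms: none
Why: Acetic-acid-buffered fluoride desilylation should free the primary allylic alcohol without acyl migration, ester cleavage or epoxide opening.

## Compound list

1 | 4-chlorobutanal | O=CCCCCl | starting material
2 | (R)-2,4-dichlorobutanal | O=C[C@H](Cl)CCCl | intermediate
3 | (2S,3R)-3,5-dichloropentan-2-ol | ClCC[C@@H](Cl)[C@H](C)O | intermediate
4 | triethyl[(2S,3R)-3,5-dichloropentan-2-yloxy]silane | ClCC[C@@H](Cl)[C@H](C)O[Si](CC)(CC)CC | intermediate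
5 | triethyl[(2S,3R)-3-chloro-5-iodopentan-2-yloxy]silane | ICC[C@@H](Cl)[C@H](C)O[Si](CC)(CC)CC | intermediate
6 | ethyl (triphenylphosphoranylidene)acetate | CCOC(=O)C=P(c1ccccc1)(c1ccccc1)c1ccccc1 | starting material
7 | [(5R,6S)-5-chloro-1-ethoxy-1-oxo-6-(triethylsilyloxy)heptan-2-yl]triphenylphosphonium iodide | CCOC(=O)C(CC[C@@H](Cl)[C@H](C)O[Si](CC)(CC)CC)[P+](c1ccccc1)(c1ccccc1)c1ccccc1.[I-] | intermediate
8 | ethyl (5R,6S)-5-chloro-6-(triethylsilyloxy)-2-(triphenylphosphoranylidene)heptanoate | CCOC(=O)C(CC[C@@H](Cl)[C@H](C)O[Si](CC)(CC)CC)=P(c1ccccc1)(c1ccccc1)c1ccccc1 | intermediate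
9 | (R)-2,2-dimethyl-1,3-dioxolane-4-carbaldehyde | CC1(C)OC[C@@H](O1)C=O | starting material
10 | ethyltriphenylphosphonium iodide | CC[P+](c1ccccc1)(c1ccccc1)c1ccccc1.[I-] | starting material
11 | ethylidenetriphenylphosphorane | CC=P(c1ccccc1)(c1ccccc1)c1ccccc1 | intermediate
12 | (1-iodoethyl)triphenylphosphonium iodide | CC(I)[P+](c1ccccc1)(c1ccccc1)c1ccccc1.[I-] | intermediate
13 | (1-iodoethylidene)triphenylphosphorane | CC(I)=P(c1ccccc1)(c1ccccc1)c1ccccc1 | intermediate
14 | (S,Z)-4-(2-iodoprop-1-en-1-yl)-2,2-dimethyl-1,3-dioxolane | CC1(C)OC[C@@H](O1)/C=C(/C)I | intermediate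
15 | allyltributylstannane | C=CC[Sn](CCCC)(CCCC)CCCC | starting material
16 | (S,Z)-2,2-dimethyl-4-(2-methylpenta-1,4-dien-1-yl)-1,3-dioxolane | CC1(C)OC[C@@H](O1)/C=C(/C)CC=C | intermediate
17 | (2S,3Z)-4-methylhepta-3,6-diene-1,2-diol | OC[C@@H](O)/C=C(/C)CC=C | intermediate
18 | (2S,3Z)-1-(tert-butyldimethylsilyloxy)-4-methylhepta-3,6-dien-2-ol | CC(C)(C)[Si](C)(C)OC[C@@H](O)/C=C(/C)CC=C | intermediate
19 | triethyl orthoacetate | CC(OCC)(OCC)OCC | starting material
20 | tert-butyl{[(2S,3Z)-2-(1-ethoxyvinyloxy)-4-methylhepta-3,6-dien-1-yl]oxy}dimethylsilane | C=C(OCC)O[C@H](CO[Si](C)(C)C(C)(C)C)/C=C(/C)CC=C | intermediate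
21 | ethyl (3S,4E)-3-allyl-6-(tert-butyldimethylsilyloxy)-3-methylhex-4-enoate | CCOC(=O)C[C@](C)(CC=C)/C=C/CO[Si](C)(C)C(C)(C)C | intermediate
22 | (3S,4E)-3-allyl-6-(tert-butyldimethylsilyloxy)-3-methylhex-4-enal | O=CC[C@](C)(CC=C)/C=C/CO[Si](C)(C)C(C)(C)C | intermediate
23 | ethyl (2E,5S,6E)-5-allyl-8-(tert-butyldimethylsilyloxy)-2-[(3R,4S)-3-chloro-4-(triethylsilyloxy)pentyl]-5-methylocta-2,6-dienoate | CCOC(=O)/C(CC[C@@H](Cl)[C@H](C)O[Si](CC)(CC)CC)=C/C[C@](C)(CC=C)/C=C/CO[Si](C)(C)C(C)(C)C | intermediate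
24 | (2E,5S,6E)-5-allyl-8-(tert-butyldimethylsilyloxy)-2-[(3R,4S)-3-chloro-4-(triethylsilyloxy)pentyl]-5-methylocta-2,6-dien-1-ol | OC/C(CC[C@@H](Cl)[C@H](C)O[Si](CC)(CC)CC)=C/C[C@](C)(CC=C)/C=C/CO[Si](C)(C)C(C)(C)C | intermediate
25 | tert-butyldiphenylsilyl ether of 24 at the C7 hydroxymethyl group | CC(C)(C)[Si](c1ccccc1)(c1ccccc1)OC/C(CC[C@@H](Cl)[C@H](C)O[Si](CC)(CC)CC)=C/C[C@](C)(CC=C)/C=C/CO[Si](C)(C)C(C)(C)C | intermediate
26 | (2E,4S,6E,10R,11S)-4-allyl-7-[(tert-butyldiphenylsilyloxy)methyl]-10-chloro-4-methyldodeca-2,6-diene-1,11-diol | CC(C)(C)[Si](c1ccccc1)(c1ccccc1)OC/C(CC[C@@H](Cl)[C@H](C)O)=C/C[C@](C)(CC=C)/C=C/CO | intermediate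
27 | (2E,4S,6E,10R)-4-allyl-7-[(tert-butyldiphenylsilyloxy)methyl]-10-chloro-4-methyl-11-oxododeca-2,6-dienal | CC(C)(C)[Si](c1ccccc1)(c1ccccc1)OC/C(CC[C@@H](Cl)C(C)=O)=C/C[C@](C)(CC=C)/C=C/C=O | intermediate
28 | 3-methylbut-2-enoyl chloride | CC(C)=CC(Cl)=O | starting material
29 | (2E,4S,6E,10R)-4-allyl-7-[(tert-butyldiphenylsilyloxy)methyl]-1,10-dichloro-4-methyl-11-oxododeca-2,6-dien-1-yl 3-methylbut-2-enoate (C1 epimers) | CC(C)(C)[Si](c1ccccc1)(c1ccccc1)OC/C(CC[C@@H](Cl)C(C)=O)=C/C[C@](C)(CC=C)/C=C/C(Cl)OC(=O)C=C(C)C | intermediate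
30 | (E)-γ-acyloxyallylchromium dichloride (trivalent chromium on C3, C3 epimers) | CC(C)(C)[Si](c1ccccc1)(c1ccccc1)OC/C(CC[C@@H](Cl)C(C)=O)=C/C[C@](C)(CC=C)C([Cr](Cl)Cl)/C=C/OC(=O)C=C(C)C | intermediate
31 | (1R,2E,4S,6E,10R,11S)-4-allyl-7-[(tert-butyldiphenylsilyloxy)methyl]-10-chloro-11-hydroxy-4,11-dimethylcycloundeca-2,6-dien-1-yl 3-methylbut-2-enoate | CC(C)=CC(=O)O[C@@H]1/C=C/[C@@](C)(CC=C)C/C=C(/CO[Si](c2ccccc2)(c2ccccc2)C(C)(C)C)CC[C@@H](Cl)[C@@]1(C)O | intermediate
32 | (1R,2E,4S,6E,10S,11R)-4-allyl-7-[(tert-butyldiphenylsilyloxy)methyl]-10,11-epoxy-4,11-dimethylcycloundeca-2,6-dien-1-yl 3-methylbut-2-enoate | CC(C)=CC(=O)O[C@@H]1/C=C/[C@@](C)(CC=C)C/C=C(/CO[Si](c3ccccc3)(c3ccccc3)C(C)(C)C)CC[C@@H]2O[C@]21C | intermediate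
33 | 2-methylbut-3-en-2-ol | C=CC(C)(C)O | starting material
34 | (1R,2E,4S,6E,10S,11R)-7-[(tert-butyldiphenylsilyloxy)methyl]-10,11-epoxy-4-[(2E)-4-hydroxy-4-methylpent-2-en-1-yl]-4,11-dimethylcycloundeca-2,6-dien-1-yl 3-methylbut-2-enoate | CC(C)=CC(=O)O[C@@H]1/C=C/[C@@](C)(C/C=C/C(C)(C)O)C/C=C(/CO[Si](c3ccccc3)(c3ccccc3)C(C)(C)C)CC[C@@H]2O[C@]21C | intermediate
35 | target | CC(C)=CC(=O)O[C@@H]1/C=C/[C@@](C)(C/C=C/C(C)(C)O)C/C=C(/CO)CC[C@@H]2O[C@]21C | target

## Step count and risks

Total steps: 19. Longest linear sequence: 15 (steps 5–19); steps 1–4 form the convergent branch.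

**Step 17 (Proposed new method).** What may go wrong: reduction of the α-chloro ketone by divalent chromium, attack through C3 or oligomerization instead of 11-membered closure, or poor facial control at C1/C11. The fallback uses known chemistry (Nozaki–Hiyama–Kishi alkenyl iodide macrocyclization, Sharpless epoxidation, Mitsunobu esterification); it sets out from aldehyde 22 and returns at 32. Pent-3-yn-1-ol is hydrozirconated and iodinated (Cp2Zr(H)Cl; I2) to (E)-4-iodopent-3-en-1-ol F1, which is converted (I2, PPh3, imidazole) into (E)-2,5-diiodopent-2-ene F2 and used to alkylate 6 to the ylide ethyl (E)-6-iodo-2-(triphenylphosphoranylidene)hept-5-enoate F3. Wittig reaction of F3 with 22 gives the iodo dienoate F4, i-Bu2AlH the allylic alcohol F5, t-BuPh2SiCl the silyl ether F6, HF·pyridine the C1 alcohol F7 and MnO2 the enal F8. CrCl2 with NiCl2 (cat.) in DMSO/THF at high dilution closes the C1–C11 bond to the macrocyclic (10E)-allylic alcohol F9 (C1 epimers). Sharpless epoxidation (Ti(OiPr)4, L-(+)-diisopropyl tartrate, t-BuOOH) should convert the matched (1S) epimer into the erythro epoxy alcohol F10, and Mitsunobu esterification of F10 with 3-methylbut-2-enoic acid (PPh3, diisopropyl azodicarboxylate) inverts C1 to give 32.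

**Step 16.** What may go wrong: incomplete addition of the conjugated acyl chloride to the enal, or Lewis-acid- and HCl-induced loss of the allylic silyl ether. The fallback sets out from 27 and returns at 32. Acetyl bromide with ZnCl2 (cat.), the established reagent for turning enals into bromoallyl acetates, gives the 1-bromoallyl acetate F11. Chromium-mediated closure as in step 17 gives the chlorohydrin acetate F12 and, after base, the epoxy acetate F13. Methanolysis (K2CO3, MeOH, 0 °C) frees the (1R)-epoxy alcohol F14, which is acylated with 28 (pyridine, 4-dimethylaminopyridine) to 32.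

**Step 5.** What may go wrong: epimerization of the α-alkoxy aldehyde or low conversion with the unstabilized iodo ylide. The fallback sets out from 9 and returns at 16. Dibromoolefination (CBr4, PPh3) gives (S)-4-(2,2-dibromovinyl)-2,2-dimethyl-1,3-dioxolane F15. Trans-selective Negishi monomethylation (MeZnCl, PdCl2(DPEphos)) gives (S,Z)-4-(2-bromoprop-1-en-1-yl)-2,2-dimethyl-1,3-dioxolane F16. Stille coupling of F16 with 15 (Pd(P(t-Bu)3)2) gives 16.

## Further compounds

F1 | step 17 | (E)-4-iodopent-3-en-1-ol | C/C(I)=C\CCO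
F2 | step 17 | (E)-2,5-diiodopent-2-ene | C/C(I)=C\CCI
F3 | step 17 | ethyl (E)-6-iodo-2-(triphenylphosphoranylidene)hept-5-enoate | CCOC(=O)C(CC/C=C(\C)I)=P(c1ccccc1)(c1ccccc1)c1ccccc1
F4 | step 17 | ethyl (2E,5S,6E)-5-allyl-8-(tert-butyldimethylsilyloxy)-2-[(3E)-4-iodopent-3-en-1-yl]-5-methylocta-2,6-dienoate | CCOC(=O)/C(CC/C=C(\C)I)=C/C[C@](C)(CC=C)/C=C/CO[Si](C)(C)C(C)(C)C
F5 | step 17 | (2E,5S,6E)-5-allyl-8-(tert-butyldimethylsilyloxy)-2-[(3E)-4-iodopent-3-en-1-yl]-5-methylocta-2,6-dien-1-ol | OC/C(CC/C=C(\C)I)=C/C[C@](C)(CC=C)/C=C/CO[Si](C)(C)C(C)(C)C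
F6 | step 17 | tert-butyldiphenylsilyl ether of F5 | CC(C)(C)[Si](c1ccccc1)(c1ccccc1)OC/C(CC/C=C(\C)I)=C/C[C@](C)(CC=C)/C=C/CO[Si](C)(C)C(C)(C)C
F7 | step 17 | (2E,4S,6E,10E)-4-allyl-7-[(tert-butyldiphenylsilyloxy)methyl]-11-iodo-4-methyldodeca-2,6,10-trien-1-ol | CC(C)(C)[Si](c1ccccc1)(c1ccccc1)OC/C(CC/C=C(\C)I)=C/C[C@](C)(CC=C)/C=C/CO
F8 | step 17 | (2E,4S,6E,10E)-4-allyl-7-[(tert-butyldiphenylsilyloxy)methyl]-11-iodo-4-methyldodeca-2,6,10-trienal | CC(C)(C)[Si](c1ccccc1)(c1ccccc1)OC/C(CC/C=C(\C)I)=C/C[C@](C)(CC=C)/C=C/C=O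
F9 | step 17 | (2E,4S,6E,10E)-4-allyl-7-[(tert-butyldiphenylsilyloxy)methyl]-4,11-dimethylcycloundeca-2,6,10-trien-1-ol (C1 epimers) | OC1/C=C/[C@@](C)(CC=C)C/C=C(/CO[Si](c2ccccc2)(c2ccccc2)C(C)(C)C)CC/C=C1\C
F10 | step 17 | (1S,2E,4S,6E,10S,11S)-4-allyl-7-[(tert-butyldiphenylsilyloxy)methyl]-10,11-epoxy-4,11-dimethylcycloundeca-2,6-dien-1-ol | O[C@H]1/C=C/[C@@](C)(CC=C)C/C=C(/CO[Si](c3ccccc3)(c3ccccc3)C(C)(C)C)CC[C@@H]2O[C@]21C
F11 | step 16 | (2E,4S,6E,10R)-4-allyl-1-bromo-7-[(tert-butyldiphenylsilyloxy)methyl]-10-chloro-4-methyl-11-oxododeca-2,6-dien-1-yl acetate (C1 epimers) | CC(=O)OC(Br)/C=C/[C@@](C)(CC=C)C/C=C(/CO[Si](c1ccccc1)(c1ccccc1)C(C)(C)C)CC[C@@H](Cl)C(C)=O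
F12 | step 16 | (1R,2E,4S,6E,10R,11S)-4-allyl-7-[(tert-butyldiphenylsilyloxy)methyl]-10-chloro-11-hydroxy-4,11-dimethylcycloundeca-2,6-dien-1-yl acetate | CC(=O)O[C@@H]1/C=C/[C@@](C)(CC=C)C/C=C(/CO[Si](c2ccccc2)(c2ccccc2)C(C)(C)C)CC[C@@H](Cl)[C@@]1(C)O
F13 | step 16 | (1R,2E,4S,6E,10S,11R)-4-allyl-7-[(tert-butyldiphenylsilyloxy)methyl]-10,11-epoxy-4,11-dimethylcycloundeca-2,6-dien-1-yl acetate | CC(=O)O[C@@H]1/C=C/[C@@](C)(CC=C)C/C=C(/CO[Si](c3ccccc3)(c3ccccc3)C(C)(C)C)CC[C@@H]2O[C@]21C
F14 | step 16 | (1R,2E,4S,6E,10S,11S)-4-allyl-7-[(tert-butyldiphenylsilyloxy)methyl]-10,11-epoxy-4,11-dimethylcycloundeca-2,6-dien-1-ol | O[C@@H]1/C=C/[C@@](C)(CC=C)C/C=C(/CO[Si](c3ccccc3)(c3ccccc3)C(C)(C)C)CC[C@@H]2O[C@]21C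
F15 | step 5 | (S)-4-(2,2-dibromovinyl)-2,2-dimethyl-1,3-dioxolane | CC1(C)OC[C@@H](O1)C=C(Br)Br
F16 | step 5 | (S,Z)-4-(2-bromoprop-1-en-1-yl)-2,2-dimethyl-1,3-dioxolane | CC1(C)OC[C@@H](O1)/C=C(/C)Br
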